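**Strategy.** Everything rests on the C3–C1′ disconnection. C3 of the lactone ring is an acyloxy-bearing stereocentre flanked by two methylene groups, C4 of the isochromanone ring and C1′ of the side chain: an ester of a dialkyl carbinol. The bond is made by a nickel-hydride enantioconvergent alkyl–alkyl coupling that joins a racemic 1-bromo-2-arylethyl benzoate, formed in the flask from the arylacetaldehyde and benzoyl bromide, to the terminal olefin (S)-10-methoxyundec-1-ene. One operation unites both halves, sets (R)-C3 under catalyst control from a racemate and installs the future ring oxygen O2. Bromination, debenzoylation, carbonylative lactonisation and hydrogenolysis finish the isochromanone.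

Key step: step 4

Assumption: the sense of induction of the nickel/bis(oxazoline) catalyst in step 4 is not predicted here; the ligand enantiomer that gives (R) at C3 would be chosen in a trial coupling of phenylacetaldehyde, benzoyl bromide and 1-octene, the antipode being equally available.
Remark: alkoxide salts that differ from a numbered compound only by deprotonation before work-up are not numbered separately.

Step 1
Reactants: 1 3,5-bis(benzyloxy)benzaldehyde
Product: 3 2-[3,5-bis(benzyloxy)phenyl]acetaldehyde, via methyl enol ether 2 (not isolated)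
Conditions: MeOCH2PPh3Cl, KOtBu, THF, 0 °C to rt; then 2 M aq. HCl added to the same flask, 50 °C
Reagents that add atoms: (methoxymethyl)triphenylphosphonium chloride COC[P+](c1ccccc1)(c1ccccc1)c1ccccc1.[Cl-] (gives the new aldehyde carbon); water O (gives the carbonyl oxygen)
Why: Wittig methoxymethylenation followed by acid hydrolysis of the enol ether is the standard one-carbon homologation of an aryl aldehyde; benzyl aryl ethers should tolerate dilute acid and no stereocentre is formed.

Step 2
Reactants: 4 8-bromooct-1-ene; 5 (S)-2-methyloxirane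
Product: 7 (2S)-undec-10-en-2-ol, via oct-7-enylmagnesium bromide 6 (not isolated)
Conditions: Mg, THF, 40 °C; then CuI (10 mol %), 5, −30 to 0 °C; aq. NH4Cl work-up
Reagents that add atoms: none
Why: Copper-catalysed Grignard opening of a terminal epoxide should occur at the unsubstituted carbon, so the C–O bond at the stereocentre is untouched and the (S) configuration of 5 is carried over unchanged.

Step 3
Reactants: 7 (2S)-undec-10-en-2-ol
Product: 8 (10S)-10-methoxyundec-1-ene
Conditions: NaH, MeI, THF, 0 °C to rt
Reagents that add atoms: iodomethane CI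
Why: Williamson etherification alkylates oxygen only, so the carbinol stereocentre is not touched.

Step 4
Reactants: 3 2-[3,5-bis(benzyloxy)phenyl]acetaldehyde; 8 (10S)-10-methoxyundec-1-ene
Product: 10 (2R,12S)-1-[3,5-bis(benzyloxy)phenyl]-12-methoxytridecan-2-yl benzoate, via racemic 1-bromoalkyl benzoate 9 (not isolated)
Conditions: BzBr, ZnBr2 (2 mol %), Et2O, 0 °C to rt; then 8, NiBr2·glyme (10 mol %), chiral Ph-BOX ligand [2,2′-(propane-2,2-diyl)bis(4-phenyl-4,5-dihydrooxazole), enantiomer per the assumption, 12 mol %], (EtO)3SiH, K3PO4·H2O, Et2O/DMA, 0 °C to rt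
Reagents that add atoms: benzoyl bromide O=C(Br)c1ccccc1
Why: Benzoyl bromide adds across the aldehyde C=O of 3 to give racemic bromo ester 9; a nickel hydride formed from NiBr2·glyme, the ligand and the silane inserts olefin 8 in the anti-Markovnikov sense to a primary alkylnickel, bromine abstraction from 9 by low-valent nickel gives a planar α-benzoyloxy radical that erases the configuration of both enantiomers, and radical capture followed by reductive elimination from trivalent nickel forms the C3–C1′ bond. The closest known reaction type is the nickel-catalysed enantioconvergent reductive coupling of racemic 1-bromoalkyl esters (from an aldehyde and an acyl bromide) with olefins and a hydrosilane, including its one-pot four-component form. No ring is closed in this step. The new stereocentre C3 (R) is set by the chiral ligand on nickel at the radical-capture and reductive-elimination stage, with the benzoate carbonyl as the coordinating group, so both enantiomers of 9 should converge on one product and the remote (S)-methoxy centre of 8 has no influence. The step needs linear regioselectivity, which the monosubstituted terminal alkene secures, and C–Br activation in preference to loss of HBr towards the styryl benzoate, which the mild base and low temperature are meant to secure; benzyl ethers and the aliphatic methyl ether should be inert.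

Step 5
Reactants: 10 (2R,12S)-1-[3,5-bis(benzyloxy)phenyl]-12-methoxytridecan-2-yl benzoate
Product: 11 (2R,12S)-1-[3,5-bis(benzyloxy)-2-bromophenyl]-12-methoxytridecan-2-yl benzoate
Conditions: NBS (1.0 equiv), MeCN, 0 °C, dark
Reagents that add atoms: N-bromosuccinimide O=C1CCC(=O)N1Br
Why: Electrophilic aromatic bromination should go to the position ortho to the alkyl group and para to a benzyloxy group (the two such positions are equivalent by symmetry) and not to the hindered carbon between the two benzyloxy groups; the stereocentres are not involved.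

Step 6
Reactants: 11 (2R,12S)-1-[3,5-bis(benzyloxy)-2-bromophenyl]-12-methoxytridecan-2-yl benzoate
Product: 12 (2R,12S)-1-[3,5-bis(benzyloxy)-2-bromophenyl]-12-methoxytridecan-2-ol
Conditions: K2CO3 (0.5 equiv), MeOH/THF, 40 °C
Reagents that add atoms: none
Why: Base-catalysed transesterification cleaves the benzoate at the acyl carbon, so the C–O bond at the carbinol centre and its (R) configuration are retained.

Step 7
Reactants: 12 (2R,12S)-1-[3,5-bis(benzyloxy)-2-bromophenyl]-12-methoxytridecan-2-ol
Product: 13 (3R)-6,8-bis(benzyloxy)-3-[(10S)-10-methoxyundecyl]-3,4-dihydro-1H-isochromen-1-one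
Conditions: Pd(OAc)2 (5 mol %), Xantphos (6 mol %), CO (1 atm), Et3N, toluene, 100 °C
Reagents that add atoms: carbon monoxide [C-]#[O+]
Why: Palladium-catalysed intramolecular alkoxycarbonylation: zerovalent palladium inserts into the aryl C–Br bond, CO inserts, and the pendant secondary hydroxyl traps the acylpalladium to close the six-membered lactone; the C3–O bond is not broken, so configuration is kept.

Step 8
Reactants: 13 (3R)-6,8-bis(benzyloxy)-3-[(10S)-10-methoxyundecyl]-3,4-dihydro-1H-isochromen-1-one
Product: 14 (3R)-6,8-dihydroxy-3-[(10S)-10-methoxyundecyl]-3,4-dihydro-1H-isochromen-1-one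
Conditions: H2 (1 atm), 10% Pd/C, EtOAc/MeOH, rt
Reagents that add atoms: none
Why: Hydrogenolysis should remove both benzyl aryl ethers, while the lactone, the aliphatic methyl ether and both stereocentres (neither is benzylic) should be untouched.

**Compound list**

1 | 3,5-bis(benzyloxy)benzaldehyde | O=Cc1cc(OCc2ccccc2)cc(OCc2ccccc2)c1 | starting material
2 | 1,3-bis(benzyloxy)-5-(2-methoxyethenyl)benzene (E/Z mixture, not isolated) | COC=Cc1cc(OCc2ccccc2)cc(OCc2ccccc2)c1 | intermediate
3 | 2-[3,5-bis(benzyloxy)phenyl]acetaldehyde | O=CCc1cc(OCc2ccccc2)cc(OCc2ccccc2)c1 | intermediate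
4 | 8-bromooct-1-ene | C=CCCCCCCBr | starting material
5 | (S)-2-methyloxirane | C[C@H]1CO1 | starting material
6 | oct-7-enylmagnesium bromide (not isolated) | C=CCCCCCC[Mg]Br | intermediate
7 | (2S)-undec-10-en-2-ol | C[C@H](O)CCCCCCCC=C | intermediate
8 | (10S)-10-methoxyundec-1-ene | CO[C@@H](C)CCCCCCCC=C | intermediate
9 | racemic 2-[3,5-bis(benzyloxy)phenyl]-1-bromoethyl benzoate (not isolated) | O=C(OC(Br)Cc1cc(OCc2ccccc2)cc(OCc2ccccc2)c1)c1ccccc1 | intermediate
10 | (2R,12S)-1-[3,5-bis(benzyloxy)phenyl]-12-methoxytridecan-2-yl benzoate | CO[C@@H](C)CCCCCCCCC[C@@H](OC(=O)c1ccccc1)Cc1cc(OCc2ccccc2)cc(OCc2ccccc2)c1 | intermediate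
11 | (2R,12S)-1-[3,5-bis(benzyloxy)-2-bromophenyl]-12-methoxytridecan-2-yl benzoate | CO[C@@H](C)CCCCCCCCC[C@@H](OC(=O)c1ccccc1)Cc1cc(OCc2ccccc2)cc(OCc2ccccc2)c1Br | intermediate
12 | (2R,12S)-1-[3,5-bis(benzyloxy)-2-bromophenyl]-12-methoxytridecan-2-ol | CO[C@@H](C)CCCCCCCCC[C@@H](O)Cc1cc(OCc2ccccc2)cc(OCc2ccccc2)c1Br | intermediate
13 | (3R)-6,8-bis(benzyloxy)-3-[(10S)-10-methoxyundecyl]-3,4-dihydro-1H-isochromen-1-one | CO[C@@H](C)CCCCCCCCC[C@@H]1Cc2cc(OCc3ccccc3)cc(OCc3ccccc3)c2C(=O)O1 | intermediate
14 | (3R)-6,8-dihydroxy-3-[(10S)-10-methoxyundecyl]-3,4-dihydro-1H-isochromen-1-one | CO[C@@H](C)CCCCCCCCC[C@@H]1Cc2cc(O)cc(O)c2C(=O)O1 | target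

**Step count.** Total: 8 steps. Longest linear sequence: 7 steps (steps 2, 3, 4, 5, 6, 7, 8, from 8-bromooct-1-ene).

**Steps most likely to fail**

1. Step 4 (key coupling). What may go wrong: loss of HBr from the bromo ester to a styryl benzoate before radical capture, reduction of the C–Br bond by the nickel hydride, or weak facial discrimination at the radical-capture stage. Fallback (sets out from 3 and 8, returns at 12): a stereospecific lithiation–borylation that forms the same C3–C1′ bond under reagent control. Aldehyde 3 would be reduced (NaBH4, MeOH) to 2-[3,5-bis(benzyloxy)phenyl]ethanol F1 and carbamoylated (iPr2NCOCl, Et3N, toluene, reflux) to 2-[3,5-bis(benzyloxy)phenyl]ethyl N,N-diisopropylcarbamate F2. Olefin 8 would be hydroborated with pinacolborane ([Ir(cod)Cl]2/dppe, CH2Cl2) to the primary pinacol boronate 2-[(10S)-10-methoxyundecyl]-4,4,5,5-tetramethyl-1,3,2-dioxaborolane F3. Deprotonation of F2 with sBuLi/(+)-sparteine (Et2O, −78 °C) should give the configurationally stable (R)-α-lithio carbamate F4, which would be trapped by F3 with retention as the lithium boronate complex F5. On warming (MgBr2·OEt2, reflux) the side-chain carbon should migrate from boron to C3 with inversion and expel the carbamate, giving the secondary pinacol boronate F6. Oxidation (NaOH, H2O2) with retention would give (2R,12S)-1-[3,5-bis(benzyloxy)phenyl]-12-methoxytridecan-2-ol F7, and bromination (NBS, MeCN, 0 °C) would rejoin the route at 12.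

2. Step 7 (carbonylative lactonisation). What may go wrong: slow oxidative addition into the electron-rich, doubly ortho-substituted aryl bromide, with protodebromination or palladium-mediated oxidation of the secondary alcohol taking over. Fallback (sets out from 12, returns at 13): bromine–lithium exchange and carboxylation in place of palladium catalysis. Treatment of 12 with n-BuLi (2.2 equiv, THF, −78 °C) should give the dilithiated alkoxide–aryllithium F8; quenching with CO2 and acidic work-up would give 2,4-bis(benzyloxy)-6-[(2R,12S)-2-hydroxy-12-methoxytridecyl]benzoic acid F9, and acid-catalysed lactonisation (TsOH, toluene, 60 °C) would give 13.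

3. Step 1 (homologation). What may go wrong: self-condensation and air oxidation of the enolisable arylacetaldehyde under the aqueous acid needed for enol-ether hydrolysis, or incomplete hydrolysis. Fallback (sets out from 1, returns at 3): epoxide isomerisation under anhydrous conditions. Corey–Chaykovsky methylenation of 1 (Me3S+ I−, KOtBu, DMSO/THF) would give racemic 2-[3,5-bis(benzyloxy)phenyl]oxirane F10, and a Meinwald rearrangement (InCl3, 5 mol %, THF, rt) with 1,2-hydride shift should give 3, to be used at once in step 4.

**Further compounds**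

F1 | step 4 | 2-[3,5-bis(benzyloxy)phenyl]ethanol | OCCc1cc(OCc2ccccc2)cc(OCc2ccccc2)c1
F2 | step 4 | 2-[3,5-bis(benzyloxy)phenyl]ethyl N,N-diisopropylcarbamate | CC(C)N(C(C)C)C(=O)OCCc1cc(OCc2ccccc2)cc(OCc2ccccc2)c1
F3 | step 4 | 2-[(10S)-10-methoxyundecyl]-4,4,5,5-tetramethyl-1,3,2-dioxaborolane | CO[C@@H](C)CCCCCCCCCB1OC(C)(C)C(C)(C)O1
F4 | step 4 | (1R)-2-[3,5-bis(benzyloxy)phenyl]-1-lithioethyl N,N-diisopropylcarbamate (sparteine complex, not isolated) | CC(C)N(C(C)C)C(=O)O[C@H]([Li])Cc1cc(OCc2ccccc2)cc(OCc2ccccc2)c1
F5 | step 4 | lithium boronate complex of F4 and F3 (not isolated) | CO[C@@H](C)CCCCCCCCC[B-]1(OC(C)(C)C(C)(C)O1)[C@H](Cc1cc(OCc2ccccc2)cc(OCc2ccccc2)c1)OC(=O)N(C(C)C)C(C)C.[Li+]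
F6 | step 4 | 2-[(2R,12S)-1-[3,5-bis(benzyloxy)phenyl]-12-methoxytridecan-2-yl]-4,4,5,5-tetramethyl-1,3,2-dioxaborolane | CO[C@@H](C)CCCCCCCCC[C@@H](B1OC(C)(C)C(C)(C)O1)Cc1cc(OCc2ccccc2)cc(OCc2ccccc2)c1
F7 | step 4 | (2R,12S)-1-[3,5-bis(benzyloxy)phenyl]-12-methoxytridecan-2-ol | CO[C@@H](C)CCCCCCCCC[C@@H](O)Cc1cc(OCc2ccccc2)cc(OCc2ccccc2)c1
F8 | step 7 | dilithiated alkoxide–aryllithium from 12 (not isolated) | CO[C@@H](C)CCCCCCCCC[C@@H](O[Li])Cc1cc(OCc2ccccc2)cc(OCc2ccccc2)c1[Li]
F9 | step 7 | 2,4-bis(benzyloxy)-6-[(2R,12S)-2-hydroxy-12-methoxytridecyl]benzoic acid | CO[C@@H](C)CCCCCCCCC[C@@H](O)Cc1cc(OCc2ccccc2)cc(OCc2ccccc2)c1C(=O)O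
F10 | step 1 | racemic 2-[3,5-bis(benzyloxy)phenyl]oxirane | C1OC1c1cc(OCc2ccccc2)cc(OCc2ccccc2)c1
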